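3 questions stand on this flask, and I answer them with one number.

    coupling partner + catalyst + right-handed substrate → catalyst + right-handed product (k1 = 200 M⁻² s⁻¹)
    coupling partner + catalyst + left-handed substrate → catalyst + left-handed product (k2 = 18000 M⁻² s⁻¹)
    left-handed substrate ⇌ right-handed substrate (k3 = 0.050 s⁻¹)

left-handed substrate 22 mM; coupling partner 2.50 equiv (fed, over 30 s); catalyst 2.5 mol%; right-handed substrate 22 mM; time 1.5 h; the fed solution adds 0.10 times the starting volume

1. the state of affairs at 1.5 h: stopped, and by what, or still going (no working catalyst is left / all of the left-handed substrate has reacted / it is still moving / forward and back rates have come level / the coupling partner has run out first)
2. the left-handed product standing at 1.5 h, as a percentage of the left-handed substrate and right-handed substrate together charged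
3. the right-handed product standing at 1.5 h, as a percentage of the left-handed substrate and right-handed substrate together charged

- catalyst is single-handed; left-handed substrate and right-handed substrate are mirror images of each other, charged as a racemate, each of them at the stated concentration
- every charge counts on the volume at the start, and the solution that is fed holds the whole dose
- the reaction counts as stopped when no species that holds the left-handed substrate and right-handed substrate together changes by six tenths of a point or more over the second half of the time
- run time (flask): 1.5 h

- The charges count on the left-handed substrate, so in this flask c(catalyst) is 0.550 mM, and the coupling partner charge of 55.0 mM is more than the 44.0 mM of substrate together, so I expect the substrate to be used up.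
- The racemization relaxation half-life of 0.116 min is far shorter than the 1.5 h allowed, so I expect the flask to stop well inside the time.
- Right-handed substrate has two exits, pseudo-first-order coupling and racemization at 0.050 s⁻¹.
- I replace the rising and falling c(coupling partner) by a mean of 27.5 mM, half its charge, and get 0.0605: this is the leak number, the coupling rate of right-handed substrate over its racemization rate.
- Right-handed substrate is half of the substrate, and the share L/(1+L) of it leaks, so I commit to 2.85 % right-handed product and 97.2 % left-handed product.
- As a test, the same mean gives left-handed substrate a coupling rate of 0.272 s⁻¹, faster than racemization, yet 15.5 % of it racemizes to right-handed substrate, which raises my figure, while the low c(coupling partner) early in the feed lowers it; in this flask I trust the leak number for the size of my figure, not for its last digit.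
- The forecast says all of the left-handed substrate has reacted, with 93.2 % left-handed and 6.8 % right-handed product, “taking the catalyst and partner charges on total substrate”; I take them on the left-handed substrate, and my right-handed figure is lower.
- The simulation gives: all of the left-handed substrate has reacted, with 97.4 % left-handed and 2.58 % right-handed product. In the neighbour flask with 1.5 mol% of catalyst, the same mean gives a leak number of 0.0363 and so 1.75 % right-handed product; that neighbour flask holds 97.9 % left-handed product, and its right-handed product stands higher than reckoned, at 2.13 %.

All constants were chosen freely; no experiment stands behind them.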